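**Plan**

1. The two epoxides are removed first (last-step, catalyst-controlled epoxidation of the C3=C4 and C7=C8 E-olefins). The C12 exo-methylene and C11–H then go back to a bridgehead enone C11=C12–C13=O (Mannich methylenation, conjugate hydride addition).
2. Ring A and the twelve-membered ring are cut together at C13–C14 and C1–C15. Ring A (C1, C14, C13, C12, C11, C15) is a cyclohexene retron whose bridgeheads C1 and C11 are already joined by the C2–C10 chain, so a 1-silyloxy diene C13=C12–C11=C15 (chain on the inner carbon C11) and an E-enoate C14=C1 (chain on C1) close both rings in one type 2 intramolecular Diels–Alder reaction.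
3. Helpers: the silyl enol ether holds C13 at the level of the later ketone and fixes the regiochemistry; the C14 ester activates the dienophile and leaves afterwards as CO2 from the β-keto ester.
4. Forward: geranyl acetate supplies C2–C9 with both E-olefins; vinylation (C1, C14), sulfone acylation by an isopropylidene lactone (C10–C13, C15), cross-metathesis and enol silylation give the acyclic tetraene; then cycloaddition, ring-A adjustment and epoxidation.
5. Stereochemistry: C10 by oxazaborolidine reduction; C1 from C10 in the cycloaddition (allylic 1,3-strain); C11 by hydride delivery anti to the macrocyclic bridge; C3, C4, C7, C8 by the L-series Shi ketone acting on E-olefins.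

Key step: step 12

Remark: atoms are numbered as in verticillane (ring A = C1, C14, C13, C12, C11, C15; twelve-membered ring = C1 to C11 plus C15; C18 on C12); acyclic intermediates are discussed with the numbers their atoms have in the target.
Assumption: the enantiomer of the fructose-derived Shi ketone (made from L-sorbose) is taken as an available catalyst.

Step 1
Reactants: 1 geranyl acetate
Product: 2 (2E,6E)-8-hydroxy-3,7-dimethylocta-2,6-dien-1-yl acetate
Conditions: SeO2 (cat.), t-BuOOH, salicylic acid (cat.), CH2Cl2, rt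
Reagents that add atoms: tert-butyl hydroperoxide, CC(C)(C)OO
Why: Selenium dioxide allylic oxidation (ene reaction, then [2,3]-sigmatropic shift) should attack the distal olefin at its E-methyl group, the proximal olefin being deactivated by the allylic acetate, so the 6E geometry is kept.

Step 2
Reactants: 2 (2E,6E)-8-hydroxy-3,7-dimethylocta-2,6-dien-1-yl acetate
Product: 3 (2E,6E)-2,6-dimethyldeca-2,6,9-trien-1-ol
Conditions: CH2=CHMgBr (3 equiv), Li2CuCl4 (cat.), THF, −20 → 0 °C
Reagents that add atoms: vinylmagnesium bromide, C=C[Mg]Br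
Why: Copper-catalysed Grignard substitution of the primary allylic acetate at its α-carbon (SN2 type) should keep the E-olefin and brings in C1 and C14 as a base-stable vinyl group.

Step 3
Reactants: 3 (2E,6E)-2,6-dimethyldeca-2,6,9-trien-1-ol
Product: 5 {[(2E,6E)-2,6-dimethyldeca-2,6,9-trien-1-yl]sulfonyl}benzene, via allylic bromide 4 (not isolated)
Conditions: PBr3, pyridine (cat.), Et2O, −10 °C; crude bromide, then PhSO2Na, DMF, rt
Reagents that add atoms: sodium benzenesulfinate, [Na+].[O-]S(=O)c1ccccc1
Why: Bromination of the primary allylic alcohol and S-alkylation of the sulfinate at the primary carbon (SN2) should give the allylic sulfone without change of olefin geometry.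

Step 4
Reactants: 6 diethyl (2-oxooxolan-3-yl)phosphonate
Product: 7 3-(propan-2-ylidene)oxolan-2-one
Conditions: NaH, THF, 0 °C; acetone, rt → 50 °C
Reagents that add atoms: acetone, CC(C)=O
Why: Horner–Wadsworth–Emmons olefination of acetone gives the tetrasubstituted alkylidene lactone that carries C10–C13, C15 and both C15 methyl groups.

Step 5
Reactants: 5 {[(2E,6E)-2,6-dimethyldeca-2,6,9-trien-1-yl]sulfonyl}benzene; 7 3-(propan-2-ylidene)oxolan-2-one
Product: 9 (6E,10E)-2,6,10-trimethyl-5-(phenylsulfonyl)-3-{2-[(triethylsilyl)oxy]ethyl}tetradeca-2,6,10,13-tetraen-4-one (racemic at the sulfonyl carbon), via dilithium alkoxide enolate 8 (not isolated)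
Conditions: 5 (2.1 equiv), n-BuLi (2.05 equiv), THF, −78 °C; 7 (1 equiv), −78 → −40 °C; then Et3SiCl, −78 → 0 °C; aq NH4Cl (excess 5 recovered)
Reagents that add atoms: chlorotriethylsilane, CC[Si](Cl)(CC)CC
Why: Claisen-type acylation of the lithiated allylic sulfone at its α-carbon by the lactone forms C9–C10 (conjugate addition is blocked by the β,β-dimethyl terminus), and the ring-opened primary alkoxide is silylated in the same flask; the sulfonyl-bearing stereocenter is removed in step 6.

Step 6
Reactants: 9 (6E,10E)-2,6,10-trimethyl-5-(phenylsulfonyl)-3-{2-[(triethylsilyl)oxy]ethyl}tetradeca-2,6,10,13-tetraen-4-one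
Product: 10 (6E,10E)-2,6,10-trimethyl-3-{2-[(triethylsilyl)oxy]ethyl}tetradeca-2,6,10,13-tetraen-4-one
Conditions: SmI2, THF/MeOH, −78 °C
Reagents that add atoms: none
Why: Reductive desulfonylation of the β-keto sulfone (ketyl formation, loss of sulfinate, α-protonation of the samarium enolate) should leave C9 as CH2 with the C7=C8 olefin in place.

Step 7
Reactants: 10 (6E,10E)-2,6,10-trimethyl-3-{2-[(triethylsilyl)oxy]ethyl}tetradeca-2,6,10,13-tetraen-4-one
Product: 11 (4R,6E,10E)-2,6,10-trimethyl-3-{2-[(triethylsilyl)oxy]ethyl}tetradeca-2,6,10,13-tetraen-4-ol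
Conditions: (S)-2-methyl-CBS-oxazaborolidine (20 mol %), catecholborane, toluene, −78 °C; MeOH, aq NaOH work-up
Reagents that add atoms: none
Why: Corey–Bakshi–Shibata reduction, in which the α-branched alkenyl group acts as the large and the CH2 group as the small substituent, so the (S)-catalyst should give the R carbinol (C10 of the target); catecholborane spares the olefins.

Step 8
Reactants: 11 (4R,6E,10E)-2,6,10-trimethyl-3-{2-[(triethylsilyl)oxy]ethyl}tetradeca-2,6,10,13-tetraen-4-ol
Product: 12 (4R,6E,10E)-2,6,10-trimethyl-3-{2-[(triethylsilyl)oxy]ethyl}tetradeca-2,6,10,13-tetraen-4-yl acetate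
Conditions: Ac2O, DMAP (cat.), pyridine, CH2Cl2, 0 °C → rt
Reagents that add atoms: acetic anhydride, CC(=O)OC(C)=O
Why: Standard acylation installs the C10 acetate of the target with retention.

Step 9
Reactants: 12 (4R,6E,10E)-2,6,10-trimethyl-3-{2-[(triethylsilyl)oxy]ethyl}tetradeca-2,6,10,13-tetraen-4-yl acetate
Product: 13 methyl (2E,5E,9E,12R)-12-acetoxy-6,10,14-trimethyl-13-{2-[(triethylsilyl)oxy]ethyl}pentadeca-2,5,9,13-tetraenoate
Conditions: methyl acrylate (5 equiv), second-generation Grubbs catalyst RuCl2(=CHPh)(H2IMes)(PCy3) (5 mol %), 1,4-benzoquinone (cat.), CH2Cl2, 40 °C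
Reagents that add atoms: methyl acrylate, C=CC(=O)OC
Why: Olefin cross-metathesis of the only monosubstituted olefin with the acrylate should give the E-enoate, the tri- and tetrasubstituted olefins being inert to the catalyst.

Step 10
Reactants: 13 methyl (2E,5E,9E,12R)-12-acetoxy-6,10,14-trimethyl-13-{2-[(triethylsilyl)oxy]ethyl}pentadeca-2,5,9,13-tetraenoate
Product: 14 methyl (2E,5E,9E,12R)-12-acetoxy-6,10,14-trimethyl-13-(2-oxoethyl)pentadeca-2,5,9,13-tetraenoate
Conditions: (COCl)2, DMSO, CH2Cl2, −78 → −30 °C; then Et3N, −78 → 0 °C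
Reagents that add atoms: none
Why: Swern oxidation converts a primary triethylsilyl ether directly into the aldehyde (chloride-assisted O–Si cleavage, alkoxysulfonium ylide collapse), and the tetrasubstituted β,γ-olefin does not move into conjugation easily.

Step 11
Reactants: 14 methyl (2E,5E,9E,12R)-12-acetoxy-6,10,14-trimethyl-13-(2-oxoethyl)pentadeca-2,5,9,13-tetraenoate
Product: 15 methyl (2E,5E,9E,12R)-12-acetoxy-6,10,14-trimethyl-13-{(E)-2-[(triethylsilyl)oxy]ethenyl}pentadeca-2,5,9,13-tetraenoate
Conditions: Et3SiOTf, Et3N, CH2Cl2, −78 → 0 °C; filtration through Et3N-deactivated silica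
Reagents that add atoms: triethylsilyl trifluoromethanesulfonate, CC[Si](CC)(CC)OS(=O)(=O)C(F)(F)F
Why: Soft enolisation of the aldehyde at its only acidic position (C12) gives the 1-silyloxy diene, and the E enol ether is expected because the Z isomer would press the silyloxy group against the fully substituted C11.

Step 12
Reactants: 15 methyl (2E,5E,9E,12R)-12-acetoxy-6,10,14-trimethyl-13-{(E)-2-[(triethylsilyl)oxy]ethenyl}pentadeca-2,5,9,13-tetraenoate
Product: 17 methyl (1R,10R,13R,14R)-10-acetoxy-13-hydroxy-18-norverticilla-3E,7E,11-triene-14-carboxylate, via triethylsilyl ether 16 (not isolated)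
Conditions: PhMe (0.002 M), BHT (cat.), N,O-bis(trimethylsilyl)acetamide (trace), 150 °C, sealed tube; then HF·pyridine, THF, 0 °C
Reagents that add atoms: none
Why: A concerted, asynchronous [4+2] cycloaddition (type 2 intramolecular Diels–Alder reaction, the tether leaving the diene at its inner carbon C11) joins C13 to C14 and C15 to C1. The closest known reaction type is the type 2 intramolecular Diels–Alder reaction of 2-substituted 1,1-dimethylbutadienes that gives bridgehead-olefinic bicyclo[n.3.1] systems with a gem-dimethyl one-carbon bridge, together with macrocycle-forming intramolecular Diels–Alder reactions. Ring A closes as the six-membered [4+2] ring, and the twelve-membered ring closes in the same event through the C1–C15 bond as the 1,3-bridge of a bicyclo[9.3.1] system whose C11=C12 bridgehead olefin is unstrained (E within the fourteen-membered circuit). C1 is controlled by C10: allylic 1,3-strain with the cis methyl group of C15 holds H10 in the diene plane, so C9 and the acetoxy group lie on opposite faces and the dienophile arrives on the C9 face with the tether endo and the ester exo, which should give 1R from 10R, while C13 and C14 follow from the E enol ether and the E enoate (suprafacial addition) and are erased later. The step needs the regiochemistry C13–C14/C15–C1 rather than the crossed one (a thirteen-membered bridge), which is secured by polarisation (the silyloxy group makes C15 the nucleophilic diene terminus, the ester makes C1 the electrophilic dienophile carbon), and ring closure rather than oligomerisation, which high dilution and the two rigid E-olefins of the chain should favour.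

Step 13
Reactants: 17 methyl (1R,10R,13R,14R)-10-acetoxy-13-hydroxy-18-norverticilla-3E,7E,11-triene-14-carboxylate
Product: 18 methyl (1R,10R)-10-acetoxy-13-oxo-18-norverticilla-3E,7E,11-triene-14-carboxylate (C14 epimers and enol)
Conditions: Dess–Martin periodinane, NaHCO3, CH2Cl2, 0 °C → rt
Reagents that add atoms: none
Why: Dess–Martin oxidation of the allylic alcohol gives the bridgehead enone, which with the C14 ester is a β-keto ester (C14 now epimerisable, of no consequence).

Step 14
Reactants: 18 methyl (1R,10R)-10-acetoxy-13-oxo-18-norverticilla-3E,7E,11-triene-14-carboxylate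
Product: 19 (1R,10R)-10-acetoxy-18-norverticilla-3E,7E,11-trien-13-one
Conditions: LiCl, DMSO, H2O, 130 °C
Reagents that add atoms: none
Why: Krapcho dealkoxycarbonylation (chloride attack on the methyl ester, loss of CO2) removes the activating ester from C14 under neutral conditions.

Step 15
Reactants: 19 (1R,10R)-10-acetoxy-18-norverticilla-3E,7E,11-trien-13-one
Product: 20 (1R,10R,11S)-10-acetoxy-13-[dimethyl(phenyl)silyloxy]-18-norverticilla-3E,7E,12-triene (C11–H placed as in the target; the descriptor differs only through the priorities)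
Conditions: [(Ph3P)CuH]6 (cat.), PhMe2SiH, toluene, rt
Reagents that add atoms: dimethylphenylsilane, C[SiH](C)c1ccccc1
Why: Copper hydride conjugate reduction, in which hydride should add to the bridgehead β-carbon C11 from the face opposite the twelve-membered bridge (H11 cis to H1) and the enolate is trapped regiospecifically at C12–C13 as the silyl enol ether.

Step 16
Reactants: 20 (1R,10R,11S)-10-acetoxy-13-[dimethyl(phenyl)silyloxy]-18-norverticilla-3E,7E,12-triene
Product: 23 (1R,10R,11R)-10-acetoxyverticilla-3E,7E,12(18)-trien-13-one, via Mannich base 21 (not isolated), via ammonium iodide 22 (not isolated)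
Conditions: CH2=NMe2+ I− (Eschenmoser's salt), CH2Cl2, rt; then MeI; then aq NaHCO3, CH2Cl2
Reagents that add atoms: Eschenmoser's salt (N,N-dimethylmethyleneiminium iodide), C=[N+](C)C.[I-]
Why: Mannich reaction of the silyl enol ether at C12, quaternisation and Hofmann-type β-elimination give the exocyclic enone, and C11 is not epimerisable under these conditions.

Step 17
Reactants: 23 (1R,10R,11R)-10-acetoxyverticilla-3E,7E,12(18)-trien-13-one
Product: 24 (1R,3S,4S,7S,8S,10R,11R)-10-acetoxy-3,4:7,8-diepoxyverticill-12(18)-en-13-one (CNP0339728.1)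
Conditions: L-series Shi ketone (1,2:4,5-di-O-isopropylidene-β-L-erythro-2,3-hexodiulo-2,6-pyranose, 30 mol %), Oxone (KHSO5), K2CO3, Bu4NHSO4, MeCN/dimethoxymethane, aq Na2B4O7/Na2EDTA buffer, 0 °C
Reagents that add atoms: potassium peroxymonosulfate, [K+].[O-]S(=O)(=O)OO
Why: Shi epoxidation, in which the dioxirane of the L-series ketone should attack each E-trisubstituted olefin through the spiro transition state on the face that gives the (S,S)-epoxide, while the electron-poor enone is left alone.

**Compound list**

1 | geranyl acetate, (2E)-3,7-dimethylocta-2,6-dien-1-yl acetate | CC(C)=CCC/C(C)=C/COC(C)=O | starting material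
2 | (2E,6E)-8-hydroxy-3,7-dimethylocta-2,6-dien-1-yl acetate | CC(=O)OC/C=C(\C)CC/C=C(\C)CO | intermediate
3 | (2E,6E)-2,6-dimethyldeca-2,6,9-trien-1-ol | C=CC/C=C(\C)CC/C=C(\C)CO | intermediate
4 | (4E,8E)-10-bromo-5,9-dimethyldeca-1,4,8-triene | C=CC/C=C(\C)CC/C=C(\C)CBr | intermediate (not isolated)
5 | {[(2E,6E)-2,6-dimethyldeca-2,6,9-trien-1-yl]sulfonyl}benzene | C=CC/C=C(\C)CC/C=C(\C)CS(=O)(=O)c1ccccc1 | intermediate
6 | diethyl (2-oxooxolan-3-yl)phosphonate | CCOP(=O)(OCC)C1CCOC1=O | starting material
7 | 3-(propan-2-ylidene)oxolan-2-one | CC(C)=C1CCOC1=O | intermediate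
8 | dilithium salt of the ring-opened hydroxy β-keto sulfone (C13 alkoxide, C9–C10 enolate) | [Li+].[Li+].[O-]CCC(=C(C)C)C([O-])=C(/C(C)=C/CC/C(C)=C/CC=C)S(=O)(=O)c1ccccc1 | intermediate (not isolated)
9 | (6E,10E)-2,6,10-trimethyl-5-(phenylsulfonyl)-3-{2-[(triethylsilyl)oxy]ethyl}tetradeca-2,6,10,13-tetraen-4-one, racemic at C5 | C=CC/C=C(\C)CC/C=C(\C)C(C(=O)C(CCO[Si](CC)(CC)CC)=C(C)C)S(=O)(=O)c1ccccc1 | intermediate
10 | (6E,10E)-2,6,10-trimethyl-3-{2-[(triethylsilyl)oxy]ethyl}tetradeca-2,6,10,13-tetraen-4-one | C=CC/C=C(\C)CC/C=C(\C)CC(=O)C(CCO[Si](CC)(CC)CC)=C(C)C | intermediate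
11 | (4R,6E,10E)-2,6,10-trimethyl-3-{2-[(triethylsilyl)oxy]ethyl}tetradeca-2,6,10,13-tetraen-4-ol | C=CC/C=C(\C)CC/C=C(\C)C[C@@H](O)C(CCO[Si](CC)(CC)CC)=C(C)C | intermediate
12 | (4R,6E,10E)-2,6,10-trimethyl-3-{2-[(triethylsilyl)oxy]ethyl}tetradeca-2,6,10,13-tetraen-4-yl acetate | C=CC/C=C(\C)CC/C=C(\C)C[C@@H](OC(C)=O)C(CCO[Si](CC)(CC)CC)=C(C)C | intermediate
13 | methyl (2E,5E,9E,12R)-12-acetoxy-6,10,14-trimethyl-13-{2-[(triethylsilyl)oxy]ethyl}pentadeca-2,5,9,13-tetraenoate | COC(=O)/C=C/C/C=C(\C)CC/C=C(\C)C[C@@H](OC(C)=O)C(CCO[Si](CC)(CC)CC)=C(C)C | intermediate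
14 | methyl (2E,5E,9E,12R)-12-acetoxy-6,10,14-trimethyl-13-(2-oxoethyl)pentadeca-2,5,9,13-tetraenoate | COC(=O)/C=C/C/C=C(\C)CC/C=C(\C)C[C@@H](OC(C)=O)C(CC=O)=C(C)C | intermediate
15 | methyl (2E,5E,9E,12R)-12-acetoxy-6,10,14-trimethyl-13-{(E)-2-[(triethylsilyl)oxy]ethenyl}pentadeca-2,5,9,13-tetraenoate | COC(=O)/C=C/C/C=C(\C)CC/C=C(\C)C[C@@H](OC(C)=O)C(/C=C/O[Si](CC)(CC)CC)=C(C)C | intermediate
16 | methyl (1R,10R,13R,14R)-10-acetoxy-13-[(triethylsilyl)oxy]-18-norverticilla-3E,7E,11-triene-14-carboxylate | CC[Si](CC)(CC)O[C@H]1[C@H](C(=O)OC)[C@H]2C/C=C(\C)CC/C=C(\C)C[C@@H](OC(C)=O)C(=C1)C2(C)C | intermediate (not isolated)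
17 | methyl (1R,10R,13R,14R)-10-acetoxy-13-hydroxy-18-norverticilla-3E,7E,11-triene-14-carboxylate | O[C@H]1[C@H](C(=O)OC)[C@H]2C/C=C(\C)CC/C=C(\C)C[C@@H](OC(C)=O)C(=C1)C2(C)C | intermediate
18 | methyl (1R,10R)-10-acetoxy-13-oxo-18-norverticilla-3E,7E,11-triene-14-carboxylate, C14 epimers and enol | O=C1C(C(=O)OC)[C@H]2C/C=C(\C)CC/C=C(\C)C[C@@H](OC(C)=O)C(=C1)C2(C)C | intermediate
19 | (1R,10R)-10-acetoxy-18-norverticilla-3E,7E,11-trien-13-one | O=C1C[C@H]2C/C=C(\C)CC/C=C(\C)C[C@@H](OC(C)=O)C(=C1)C2(C)C | intermediate
20 | (1R,10R,11S)-10-acetoxy-13-[dimethyl(phenyl)silyloxy]-18-norverticilla-3E,7E,12-triene | C1=C(O[Si](C)(C)c3ccccc3)C[C@H]2C/C=C(\C)CC/C=C(\C)C[C@@H](OC(C)=O)[C@@H]1C2(C)C | intermediate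
21 | (1R,10R,11S)-10-acetoxy-18-(dimethylamino)verticilla-3E,7E-dien-13-one, C12 epimers | CN(C)CC1C(=O)C[C@H]2C/C=C(\C)CC/C=C(\C)C[C@@H](OC(C)=O)[C@@H]1C2(C)C | intermediate (not isolated)
22 | N-methyl ammonium iodide of 21 | C[N+](C)(C)CC1C(=O)C[C@H]2C/C=C(\C)CC/C=C(\C)C[C@@H](OC(C)=O)[C@@H]1C2(C)C.[I-] | intermediate (not isolated)
23 | (1R,10R,11R)-10-acetoxyverticilla-3E,7E,12(18)-trien-13-one | C=C1C(=O)C[C@H]2C/C=C(\C)CC/C=C(\C)C[C@@H](OC(C)=O)[C@@H]1C2(C)C | intermediate
24 | (1R,3S,4S,7S,8S,10R,11R)-10-acetoxy-3,4:7,8-diepoxyverticill-12(18)-en-13-one, CNP0339728.1 | C=C1C(=O)C[C@H]2C[C@@H]3O[C@@]3(C)CC[C@@H]3O[C@@]3(C)C[C@@H](OC(C)=O)[C@@H]1C2(C)C | target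

Total step count: 17. Longest linear sequence: 16 steps (from 1 through steps 1–3 and 5–17 to 24).

**Steps most likely to fail**

Step 12. The cycloaddition may be too slow at a temperature the silyl dienol ether tolerates, because the leading bond has to form at the fully substituted terminus C15 while a twelve-membered ring closes. Oligomerisation, sigmatropic hydrogen shift within the diene, or weak facial control could then take over. The fallback makes the two bonds one after the other by a polar annulation at low temperature instead of a concerted thermal one. It sets out from aldehyde 14, which t-BuMe2SiOTf and Et3N convert into the more robust tert-butyldimethylsilyl dienol ether F1. Under Me3SiNTf2 catalysis in CH2Cl2 at −78 °C and high dilution, a vinylogous Mukaiyama–Michael addition of C15 to C1 closes the twelve-membered ring. The silyl ketene acetal so formed then closes ring A by aldol addition to the unsaturated oxocarbenium carbon C13, giving the cyclic silyl ether F2 (mixture at C13 and C14). HF·pyridine gives the alcohol F3, and Dess–Martin oxidation brings the material back to the route at 18. Control of C1 by C10 rests on the same allylic-strain argument.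

Step 15. Hydride transfer to the fully substituted bridgehead carbon C11 may be too slow, may turn into 1,2-reduction, or may come from the wrong face. The fallback delivers the hydrogen at C11 from a π-allyl palladium hydride instead of a copper hydride. It sets out from enone 19. α-Iodination (I2, pyridine) gives the iodoenone F4, and Stille coupling with Bu3SnCH2OH (Pd(PPh3)4) gives the hydroxymethyl enone F5. Formylation (HCO2H, DCC, DMAP) gives the allylic formate F6. With Pd(OAc)2 and n-Bu3P in refluxing THF, ionisation at the primary C18–O bond, loss of CO2 and hydride transfer to the more substituted allyl terminus C11 from the metal-bearing outer face should give the exo-methylene ketone. The hindered secondary C10 acetate should ionise more slowly than the primary formate. The fallback comes back to the route at 23.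

Step 17. The catalyst may fail to override the conformational bias of the twelve-membered ring at one of the two olefins, giving poor facial selectivity, and the α-methylene ketone may be attacked in the basic peroxide medium. The fallback moves the epoxidation in front of the ring-A end game, so that it acts on a different ring conformation (sp2 C11) with no sensitive enone present. It sets out from enone 19, which under the conditions of step 17 should give the diepoxy enone F7. Conjugate reduction as in step 15 gives the silyl enol ether F8. Eschenmoser's salt with CsF gives the Mannich base F9; silicon leaves as the fluoride, so no silyl iodide reaches the epoxides. MeI gives the ammonium iodide F10, and aqueous NaHCO3 returns the material to the route at 24.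

**Further compounds**

F1 | step 12 | methyl (2E,5E,9E,12R)-12-acetoxy-13-{(E)-2-[(tert-butyldimethylsilyl)oxy]ethenyl}-6,10,14-trimethylpentadeca-2,5,9,13-tetraenoate | COC(=O)/C=C/C/C=C(\C)CC/C=C(\C)C[C@@H](OC(C)=O)C(/C=C/O[Si](C)(C)C(C)(C)C)=C(C)C
F2 | step 12 | methyl (1R,10R)-10-acetoxy-13-[(tert-butyldimethylsilyl)oxy]-18-norverticilla-3E,7E,11-triene-14-carboxylate, mixture at C13 and C14 | CC(C)(C)[Si](C)(C)OC1C(C(=O)OC)[C@H]2C/C=C(\C)CC/C=C(\C)C[C@@H](OC(C)=O)C(=C1)C2(C)C
F3 | step 12 | methyl (1R,10R)-10-acetoxy-13-hydroxy-18-norverticilla-3E,7E,11-triene-14-carboxylate, mixture at C13 and C14 | OC1C(C(=O)OC)[C@H]2C/C=C(\C)CC/C=C(\C)C[C@@H](OC(C)=O)C(=C1)C2(C)C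
F4 | step 15 | (1R,10R)-10-acetoxy-12-iodo-18-norverticilla-3E,7E,11-trien-13-one | O=C1C[C@H]2C/C=C(\C)CC/C=C(\C)C[C@@H](OC(C)=O)C(=C1I)C2(C)C
F5 | step 15 | (1R,10R)-10-acetoxy-18-hydroxyverticilla-3E,7E,11-trien-13-one | O=C1C[C@H]2C/C=C(\C)CC/C=C(\C)C[C@@H](OC(C)=O)C(=C1CO)C2(C)C
F6 | step 15 | (1R,10R)-10-acetoxy-13-oxoverticilla-3E,7E,11-trien-18-yl formate | O=C1C[C@H]2C/C=C(\C)CC/C=C(\C)C[C@@H](OC(C)=O)C(=C1COC=O)C2(C)C
F7 | step 17 | (1R,3S,4S,7S,8S,10R)-10-acetoxy-3,4:7,8-diepoxy-18-norverticill-11-en-13-one | O=C1C[C@H]2C[C@@H]3O[C@@]3(C)CC[C@@H]3O[C@@]3(C)C[C@@H](OC(C)=O)C(=C1)C2(C)C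
F8 | step 17 | (1R,3S,4S,7S,8S,10R,11S)-10-acetoxy-13-[dimethyl(phenyl)silyloxy]-3,4:7,8-diepoxy-18-norverticill-12-ene | C1=C(O[Si](C)(C)c3ccccc3)C[C@H]2C[C@@H]3O[C@@]3(C)CC[C@@H]3O[C@@]3(C)C[C@@H](OC(C)=O)[C@@H]1C2(C)C
F9 | step 17 | (1R,3S,4S,7S,8S,10R,11S)-10-acetoxy-18-(dimethylamino)-3,4:7,8-diepoxyverticillan-13-one, C12 epimers | CN(C)CC1C(=O)C[C@H]2C[C@@H]3O[C@@]3(C)CC[C@@H]3O[C@@]3(C)C[C@@H](OC(C)=O)[C@@H]1C2(C)C
F10 | step 17 | N-methyl ammonium iodide of F9 | C[N+](C)(C)CC1C(=O)C[C@H]2C[C@@H]3O[C@@]3(C)CC[C@@H]3O[C@@]3(C)C[C@@H](OC(C)=O)[C@@H]1C2(C)C.[I-]
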